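The earlier runs and the new flask were generated by integration for an exercise; scatter was added.

In a one-step world each substrate goes to product on the catalyst at its own turnover per catalyst, so two clocks describe the flask: a fast one for the left-handed substrate and a slow one for the right-handed substrate.

in all of them: gas 100 mM (held)
- winter: left-handed substrate 1.1 M; right-handed substrate 1.1 M; free catalyst 22 mM; run made earlier
- autumn: left-handed substrate 1.1 M; right-handed substrate 1.1 M; free catalyst 35 mM; run made earlier
- summer: left-handed substrate 1.7 M; right-handed substrate 1.7 M; free catalyst 16 mM; run made earlier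
- flask: left-handed substrate 1.1 M; right-handed substrate 1.1 M; free catalyst 16 mM; time 3.0 h

- winter (time / h: right-handed substrate / %, left-handed substrate / %, left-handed product / %): 0.250: 41.5, 0, 48.1; 0.667: 28.7, 0.5, 52.5; 1.33: 14.2, 0, 49.3; 2.00: 5.2, 0, 49.9; 3.00: 0, 0.2, 48.8; 4.00: 1.3, 0.4, 49.5
- autumn (time / h: right-handed substrate / %, left-handed substrate / %, left-handed product / %): 0.250: 38.1, 0, 49.9; 0.667: 18.9, 0.5, 50.0; 1.33: 3.7, 0, 49.6; 2.00: 0.2, 0, 51.2; 3.00: 0.8, 0, 50.1; 4.00: 0, 0.7, 49.6
- summer (time / h: right-handed substrate / %, left-handed substrate / %, left-handed product / %): 0.250: 45.7, 5.9, 43.6; 0.500: 40.9, 0, 50.9; 1.00: 32.9, 0.6, 52.2; 2.00: 17.2, 0.7, 50.6; 4.00: 2.0, 1.0, 50.7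

(standard deviation of a reading: 1 percentage point)

- free catalyst is single-handed; left-handed substrate and right-handed substrate are mirror images of each other, charged as a racemate, each of them at the stated concentration
- the numbers in the tables scatter by 1 percentage point (one standard deviation)
- at the start none of the gas is in solution

- whether the excess of right-handed substrate over left-handed substrate among what is left of the two reaches 80% by 3.0 h (no / yes)
- the highest excess of right-handed substrate over left-handed substrate among what is left of the two up to 3.0 h

The summer run has the flask's catalyst charge and reads 43.6% left-handed product at 0.250 h. That is a reading of 371 h⁻¹ per catalyst, at which the flask's left-handed substrate is reckoned to last 0.186 h. The winter run loses right-handed substrate between 0.250 h and 1.33 h at a reading of 25.3 h⁻¹ per catalyst. For the flask this gives 2.72 h as the slow clock: charged [right-handed substrate] over that turnover times charged [free catalyst].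

Two extremes bracket the flask. With saturated catalyst, right-handed substrate falls in a straight line and reaches zero at the slow clock, sooner than 3.0 h. With a rate proportional to [right-handed substrate], it decays on that clock and 16.6% of both substrates charged stands at 3.0 h. The winter readings taper as they fall, so this reckoning places the flask between the two. Putting the fast clock back in, the flask's right-handed substrate is reckoned to have lost 6.84% of its own charge when the fast clock ends, so this reckoning expects the excess to pass 80% early and end close to complete.

The forecast says yes, with a top of 99.5%, finding “no sign of racemisation”.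

The flask gives yes and 100%.

    free catalyst + left-handed substrate ⇌ catalyst intermediate A (K = 1.20 M⁻¹, k = 7.60 M⁻¹ s⁻¹)
    free catalyst + right-handed substrate ⇌ catalyst intermediate B (K = 2.30 M⁻¹, k = 8.90 M⁻¹ s⁻¹)
    reagent + catalyst intermediate A → free catalyst + left-handed product (k = 7.80 M⁻¹ s⁻¹)
    reagent + catalyst intermediate B → free catalyst + right-handed product (k = 0.130 M⁻¹ s⁻¹)
    reagent ⇌ dormant form (K = 4.40, k = 0.00420 s⁻¹)
    gas ⇌ reagent, rate k6*(csat - [reagent]) (kL = 0.440 s⁻¹)
    2 reagent → homo dimer (k = 0.00800 M⁻¹ s⁻¹)

The flask reaches 80% at 0.193 h, far sooner than the slow clock of 2.72 h, with right-handed substrate still standing at 45.6% of both substrates charged. At 3.00 h the flask holds right-handed substrate at 3.40% of both substrates charged, inside the bracket from zero to 16.6%, and this is 6.8% of its own charge.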